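The earlier runs and the new flask were computed from invented constants, and the scatter is random.

Oak, the earlier run, has the L and Z of dusk, dawn, winter and spring, so a rate read from it can be carried to those flasks.

| setting | oak | cedar | dusk | dawn | winter | spring |
|---|---|---|---|---|---|---|
| E | 0.050 M | 0.050 M | 0.050 M | 0.050 M (fed, over 15 h) | 0.050 M | 0.050 M |
| D | 0.10 M | 0.10 M | 0.100 M | 0.100 M | 0.100 M (fed, over 15 h) | 0.100 M (in portions, 2, over 15 h) |
| L | 1.2 mM | 1.2 mM | 1.2 mM | 1.2 mM | 1.2 mM | 1.2 mM |
| Z | 1.6 mM | 2.4 mM | 1.6 mM | 1.6 mM | 1.6 mM | 1.6 mM |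
| remark | run made earlier | run made earlier | everything together at the start | all else is in the flask from the start; the feed brings no volume worth counting | all else is in the flask from the start; the feed brings no volume worth counting | first portion at the start, last at 15 h |
| time |  |  | 20 h | 20 h | 20 h | 20 h |

| run | time / h | J / % | E / % |
|---|---|---|---|
| oak | 1.00 | 7.5 | 78.8 |
| oak | 1.33 | 10.5 | 77.4 |
| oak | 2.00 | 15.3 | 73.0 |
| oak | 3.00 | 21.6 | 65.5 |
| oak | 5.00 | 34.3 | 56.2 |
| oak | 8.00 | 47.8 | 44.9 |
| oak | 12.0 | 61.5 | 33.4 |
| cedar | 0.500 | 2.3 | 85.7 |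
| cedar | 1.00 | 6.8 | 80.5 |
| cedar | 1.50 | 9.6 | 78.2 |
| cedar | 2.50 | 16.3 | 71.6 |
| cedar | 3.00 | 19.9 | 69.1 |
| cedar | 4.00 | 25.0 | 64.0 |

(scatter of a reading: 0.5 percentage points)

* the best flask by amount of J, in percent of the E charged; "all alike" if 1.5 percentage points covers them all (dusk / dawn / winter / spring / all alike)
* amount of J at the end, in percent of the E charged, dusk
* amount of J at the end, in percent of the E charged, dawn
* amount of J at the end, in percent of the E charged, winter
* amount of J at the end, in percent of the E charged, spring



Take the clocks from the fastest. By 0.500 h in cedar, E and J together already fall 12 percentage points short of the charge, so a pool fills early. In oak that shortfall shrinks from 14 points to 5.1 points by 12.0 h, so you count everything that is not yet J as unreacted E.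

Next comes the drain of that E. Treat it as pseudo-first-order in [D] and replace the falling [D] by its mean. The D-hours, Φ, are mean [D] times time. The D-hour constant, k, is the logarithm of charged over unreacted E, divided by Φ. Oak gives 0.0157 M⁻¹ min⁻¹ at 12.0 h and 0.0153 M⁻¹ min⁻¹ at 5.00 h, two readings that each carry the scatter of 0.5 points.

At the charged D, the lifetime of E is 10.6 h, shorter than the 15 h feed, so the feeds matter. Your reckoning gives dusk 77.3%. In dawn, fed E sits 12.5 h on average, which gives 62.2%. In winter, delivered D averages half the charge during the feed, less the D eaten, taken as a third of what 50.6% of J would eat. That makes Φ 59.8 M·min and J 60.8%. Spring, reckoned alike, has Φ 56.0 M·min and J 58.4%. Dusk leads.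

The forecast names dusk, with 79.5%, 61%, 75% and 76%, and says “Winter and spring therefore come out at or below dusk, and this is the least certain part”.

The flasks give 76.9% in dusk, 60.2% in dawn, 62.5% in winter and 60.7% in spring, so dusk is best. Over the first 15 h, [D] averaged 0.0409 M in winter against 0.0920 M in dawn. Put winter's mean, then the 76.8% to 68.7% of its charge standing afterwards, into k, and you get 60.1%.

    E + L ⇌ L + G (K = 0.190, k = 16.0 M⁻¹ min⁻¹)
    D + L + G → L + J (k = 140 M⁻² min⁻¹)
    L + Z ⇌ X, settled at all times (K = 410 M⁻¹)

Now take dawn's neighbour with 0.17 M of D. The same reckoning gives 82.5%. The computed flask gives 77.0%, with 19.9% of E left, which is 5.5 points less than the reckoning; in dawn the reckoning stood 2 points above the flask.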